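Readings and results are simulated for substances that don't exist, and the scatter is random.

**The small charge.** A small charge of impurity stands against the initiator in south and north-west: 21 mM against 43.0 mM. Thursday's run holds 21.0 mM initiator against 21 mM impurity, and its monomer in chains stays near zero. So I read the impurity as taking initiator one for one. For south and north-west that leaves 22.0 mM. I call this W, the working charge: initiator charged minus impurity charged.

| flask | free monomer | initiator | impurity | remark | time |
|---|---|---|---|---|---|
| Tuesday's | 1 M | 4.3 mol% | 14 mM | run made earlier |  |
| Monday's | 1 M | 4.3 mol% | 32 mM | run made earlier |  |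
| Thursday's | 1 M | 2.1 mol% | 21 mM | run made earlier |  |
| south | 1.0 M | 4.3 mol% | 21 mM |  | 3.0 h |
| north-west | 1.0 M | 4.3 mol% | 21 mM |  | 8.0 h |

- Tuesday's (time / h: monomer in chains / %, free monomer / %): 0.333: 2, 99; 0.833: 5, 98; 1.50: 8, 92; 2.50: 20, 81; 4.00: 33, 67
- Monday's (time / h: monomer in chains / %, free monomer / %): 0.333: 0, 99; 0.833: 3, 100; 1.50: 3, 93; 2.50: 9, 91; 4.00: 18, 84
- Thursday's (time / h: monomer in chains / %, free monomer / %): 0.333: 0, 100; 0.833: 2, 97; 1.50: 0, 101; 2.50: 2, 98; 4.00: 0, 98

(each reading ± 2 percentage points)



* which of these there is most of at the end, counted by the free monomer in it, south (free monomer / monomer in chains)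
* which of these there is most of at the end, counted by the free monomer in it, north-west (free monomer / monomer in chains)
* the largest of these amounts at the end, in percent of the free monomer charged, south
* the largest of these amounts at the end, in percent of the free monomer charged, north-west

**What comes.** Tuesday's free monomer stands at 92% after 1.50 h and 67% after 4.00 h, so the loss quickens. I take it that living ends build up along a straight line. Their mean is then half the last value, and ln(charged/free) grows as W times t squared, with t the time. Tuesday's W is 29.0 mM, and its last reading gives ln(charged/free) = 0.400. Scaled to Monday's W, that gives 85.9% free monomer at 4.00 h, and Monday's reading there is 84%, about one scatter away.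

Scaled the same way by W and t squared, I expect 84.3% free monomer in south and 29.7% in north-west. The line must bend before the ends reach W, so I hold the north-west figure as low. Leave both flasks as charged: my W holds for those charges.

**The forecast.** It gives free monomer in south at 81% (76% to 86%), and free monomer in north-west at 53% (50% to 63%). It holds: “Free monomer decays roughly first order, with a short lag of under an hour”. We part on north-west, where I have 29.7% free monomer.

**The flask.** South ends with 81.5% free monomer, north-west with 64.8% monomer in chains. At 8.00 h, north-west holds 0.0125 M living end, 22.0% of its initiator and 3.64 × 10⁻⁵ M spent initiator A. Together these make 22.0 mM, which is W again.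

    free monomer + initiator → living end + monomer in chains (k = 0.149 M⁻¹ h⁻¹)
    free monomer + living end → monomer in chains + living end, rate k2*[living end]*[free monomer] (k = 15.8 M⁻¹ h⁻¹)
    initiator → spent initiator A (k = 3.28 × 10⁻⁴ h⁻¹)
    initiator + impurity → spent initiator B (k = 13700 M⁻¹ h⁻¹)

**Second flask.** North-west with 0.053 M impurity has more impurity than initiator, by 10.0 mM. W is below zero, so I expect no chains to speak of. That flask gives 0.230% monomer in chains, with 18.9% of its impurity left and 0% initiator.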